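Readings and results were computed with made-up constants, and the scatter is random.

**Earlier runs.** In the zeta run, X climbs at 0.00336 M min⁻¹ between 5.00 min and 10.0 min, a rate read from two readings. D meanwhile reads near 50.1%. Teal repeats zeta, so its D should land near the reading of 45.2% at 20.0 min.

| flask | Q | J | G | remark | time |
|---|---|---|---|---|---|
| zeta | 0.10 M | 0.18 M | 50 µM | run made earlier |  |
| alpha | 0.10 M | 0.18 M | 34 µM | run made earlier |  |
| gamma | 0.10 M | 0.18 M | 75 µM | run made earlier |  |
| green | 0.10 M (fed, over 20.0 min) | 0.180 M | 50 µM | all but Q at the start; Q goes in evenly over 20.0 min, the run ends at 20 min | 20 min |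
| violet | 0.10 M | 0.180 M | 50 µM | one stirred flow tank at steady state, fed with the mixture as stated, mean residence time 20 min |  |
| grey | 0.10 M | 0.180 M (fed, over 20.0 min) | 50 µM | all but J at the start; J goes in evenly over 20.0 min, the run ends at 20 min | 20 min |
| teal | 0.10 M | 0.180 M | 50 µM | a closed flask charged with all of it at once and left for 20 min | 20 min |

- zeta (time / min: D / %, X / %): 5.00: 45.5, 15.3; 10.0: 50.1, 32.1; 15.0: 49.1, 44.6; 20.0: 45.2, 50.2
- alpha (time / min: D / %, X / %): 1.50: 17.8, 3.0; 4.00: 36.3, 7.2; 8.00: 49.0, 17.5; 12.0: 50.3, 24.3
- gamma (time / min: D / %, X / %): 3.00: 43.9, 13.7; 6.00: 49.9, 32.7; 10.0: 43.4, 48.2; 12.0: 41.6, 54.0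

(scatter of a reading: 1 percentage point)

- the stated concentrations are those of everything mixed, before any reaction; amounts are the same in each set-up
- the feed brings no volume worth counting
- the earlier runs were made in a closed, stirred flask

- the set-up with the highest amount of D at the outlet or at the end, in percent of the Q put in ("none" if the first two lie within 2 percentage points) (green / violet / grey / teal / none)
- amount of D at the outlet or at the end, in percent of the Q put in, green
- amount of D at the outlet or at the end, in percent of the Q put in, violet
- amount of D at the outlet or at the end, in percent of the Q put in, grey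
- amount of D at the outlet or at the end, in percent of the Q put in, teal

**Bench rule.** The usual bench rule says that a reagent fed slowly starves the step consuming it and becomes the limiting reagent. Applied to grey, the rule holds X back and leaves D high.

**Its border.** The rule needs a feed slower than the consumption. Grey's J enters at 0.00900 M min⁻¹, faster than zeta's X rate. The ratio is 2.68. This ratio, the feed margin, is the feed rate of a reagent divided by the X rate read in zeta, and the border lies at one.

**This reckoning.** With a margin above one, grey should stay close to teal. The reckoning counts one J per X, and no reading shows J directly.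

**The forecast.** It names grey as best, with green 38%, violet 37%, grey 71% and teal 45.3%. Its ground for grey reads “J starvation holds step 2 back”. This differs from the reckoning above, which keeps grey near teal.

**The result.** The simulation gives green 46.4%, violet 36.8%, grey 50.9% and teal 46.0%. Grey ranks first.

    Q + G → G + D (k = 4660 L mol⁻¹ min⁻¹)
    G + D ⇌ L (K = 15.2 L mol⁻¹, k = 4910 L mol⁻¹ min⁻¹)
    J + L → G + X (k = 2420 L mol⁻¹ min⁻¹)
    J → Z (k = 0.0667 min⁻¹)

**Dose and D.** With its margin of 2.68, grey makes 44.0% of X. Grey's D stands at 50.9% through two things acting together, the reverse step from L to G + D and the end of the run at 20 min: without that step grey gives 26.5%, and at 200 min it gives 29.3%. Green's Q feed, set against the same X rate, gives a margin of 1.49, also above one. The slow dosing of Q is not the reason for green's D: dosed or charged at once, D reads 46.4% and 46.0%.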